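**Retrosynthetic overview**

1. Target 11 is 4-bromo-3-butyl-5-(dibromomethylidene)furan-2(5H)-one. The two C6–Br bonds go back to a C6 vinylsilane (ipso-bromodesilylation, then bromine addition and dehydrobromination), and C4–Br goes back to the C4–OH of a tetronic acid.
2. Feature on which the strategy rests: the lactone unit C2(=O)–O1 of the furanone ring is one molecule of CO2 bridging C3 and C5. C3 is the α-carbon of a hexanoyl chain (its other four carbons are the butyl group), C4 is the ketone carbon, and C5/C6 are the two alkyne carbons of a silyl ynone.
3. Key disconnection: C2–C3 and O1–C5 of tetronic acid 6 lead back to silyl ynone 3 and CO2 (silver-catalysed carboxylation and 5-exo-dig cyclisation). The only ring is formed in this step.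
4. Ynone 3 is an oct-1-yn-3-one (six carbons from hexanoyl, two from the alkyne), made in one step from hexanoyl chloride and a silylacetylene. The alkyne cap is tert-butyldimethylsilyl rather than trimethylsilyl, because alkynyl–SiMe3 bonds are cleaved by silver(I) salts and by amidine bases, while the bulkier alkynylsilane is not.

Key step: step 2

Assumption: the target has no stereocentre and its exocyclic alkene carries two identical bromines, so it is achiral and has no geometric isomer; "single enantiomer" therefore means the compound as drawn.

**Route**

Step 1
Reactants: 1 hexanoyl chloride; 2 tert-butyl(ethynyl)dimethylsilane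
Product: 3 1-[tert-butyl(dimethyl)silyl]oct-1-yn-3-one
Conditions: PdCl2(PPh3)2 (2 mol %), CuI (4 mol %), Et3N (1.2 equiv), THF, 20 °C
Reagents that add atoms: none
Why: Acyl Sonogashira coupling: Pd(0) inserts into the C–Cl bond, the acylpalladium is transmetalated by the copper acetylide of 2 and reductively eliminates the ynone, which at room temperature with only a slight excess of amine should outrun ketene formation from the enolisable acid chloride and leaves the hindered Si–C(sp) bond untouched.

Step 2
Reactants: 3 1-[tert-butyl(dimethyl)silyl]oct-1-yn-3-one; 4 carbon dioxide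
Product: 6 (Z)-3-butyl-5-{[tert-butyl(dimethyl)silyl]methylidene}-4-hydroxyfuran-2(5H)-one, via keto carboxylate 5 (not isolated)
Conditions: AgOAc (10 mol %), MTBD (2.0 equiv), CO2 (1.0 MPa), MeCN, 25 °C; then 1 M HCl
Reagents that add atoms: none
Why: MTBD deprotonates the only enolisable position of 3 (C3; the alkyne side has no hydrogen) and the enolate is carboxylated reversibly by CO2 to the β-keto carboxylate 5 (C2–C3 bond); silver(I) then binds the alkyne, the carboxylate oxygen adds anti across it at C5 (O1–C5 bond), and protodemetalation of the vinylsilver followed by enolisation gives the tetronate, whose salt formation with MTBD pulls the carboxylation equilibrium forward. The closest known reaction type is the silver-catalysed carboxylative cyclisation of alkyl- and aryl-terminated conjugated ynones with CO2 and an amidine or guanidine base to 5-ylidene tetronic acids. The furanone ring closes 5-exo-dig. No stereocentre is formed; the Z geometry of the exocyclic alkene (silicon cis to O1) follows from anti oxyargentation and stereoretentive protonation of the C6–Ag bond. The step needs 5-exo attack at C5 to beat 6-endo conjugate attack at C6 (which would give a 4-hydroxy-2-pyranone) and needs the C(sp)–Si bond to survive: the bulky silyl group shields C6 and polarises the silver–alkyne complex so that positive charge builds at C5 (β to silicon), and the tert-butyldimethylsilyl group, unlike trimethylsilyl, is not stripped from alkynes by silver(I) salts or amidine bases. The silyl cap also rules out silver acetylide formation and hinders conjugate addition of enolate or base at C6.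

Step 3
Reactants: 6 (Z)-3-butyl-5-{[tert-butyl(dimethyl)silyl]methylidene}-4-hydroxyfuran-2(5H)-one
Product: 7 (Z)-4-bromo-3-butyl-5-{[tert-butyl(dimethyl)silyl]methylidene}furan-2(5H)-one
Conditions: (COBr)2 (1.3 equiv), DMF (1.5 equiv), CH2Cl2, 0 → 20 °C
Reagents that add atoms: oxalyl bromide, O=C(Br)C(=O)Br
Why: Vilsmeier-type bromodehydroxylation of a vinylogous acid: the bromoiminium salt from oxalyl bromide and DMF activates the C4 hydroxyl and bromide displaces the activated oxygen at C4 by addition–elimination, as is routine for 3-substituted tetronic acids, while C3 is blocked by the butyl group and the hindered vinyl–silicon bond should resist protodesilylation by the HBr released.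

Step 4
Reactants: 7 (Z)-4-bromo-3-butyl-5-{[tert-butyl(dimethyl)silyl]methylidene}furan-2(5H)-one
Product: 9 (Z)-4-bromo-5-(bromomethylidene)-3-butylfuran-2(5H)-one, via silyl dibromide 8 (not isolated)
Conditions: Br2 (1.05 equiv), CH2Cl2, −78 → 0 °C, dark; then Bu4NF (1.1 equiv), AcOH (1.1 equiv), THF, −20 → 0 °C
Reagents that add atoms: bromine, BrBr
Why: Bromodesilylation of a vinylsilane by addition–elimination: bromine adds across the exocyclic C5=C6 bond with the electrophile entering at C6 (the cation at C5 is stabilised by O1 and by the β-silicon), and buffered fluoride then attacks silicon and expels the C5 bromide (β-elimination of a β-bromosilane), so bromine stands where silicon stood; the Z isomer (bromine away from the C4 bromine) is expected to predominate, but either geometry serves because step 5 removes this stereo-element.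

Step 5
Reactants: 9 (Z)-4-bromo-5-(bromomethylidene)-3-butylfuran-2(5H)-one
Product: 11 4-bromo-3-butyl-5-(dibromomethylidene)furan-2(5H)-one, via tribromide 10 (not isolated)
Conditions: Br2 (1.2 equiv), CH2Cl2, 20 °C, dark; excess Br2 removed; then i-Pr2NEt (1.5 equiv), CH2Cl2, 0 °C
Reagents that add atoms: bromine, BrBr
Why: Bromination–dehydrobromination: electrophilic addition of bromine to the exocyclic bromoalkene gives tribromide 10, in which the only hydrogen β to the labile C5 bromide sits on C6, so E2 elimination with the hindered amine can only give the conjugated dibromomethylidene lactone, the tetrasubstituted electron-poor C3=C4 bond being inert to bromine.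

**Compound list**

1 | hexanoyl chloride | CCCCCC(=O)Cl | starting material
2 | tert-butyl(ethynyl)dimethylsilane | C#C[Si](C)(C)C(C)(C)C | starting material
3 | 1-[tert-butyl(dimethyl)silyl]oct-1-yn-3-one | CCCCCC(=O)C#C[Si](C)(C)C(C)(C)C | intermediate
4 | carbon dioxide | O=C=O | starting material
5 | 2-butyl-5-[tert-butyl(dimethyl)silyl]-3-oxopent-4-ynoic acid, racemic, present in the flask as its MTBD-H+ carboxylate | CCCCC(C(=O)O)C(=O)C#C[Si](C)(C)C(C)(C)C | intermediate (not isolated)
6 | (Z)-3-butyl-5-{[tert-butyl(dimethyl)silyl]methylidene}-4-hydroxyfuran-2(5H)-one | CCCCC1=C(O)/C(=C/[Si](C)(C)C(C)(C)C)OC1=O | intermediate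
7 | (Z)-4-bromo-3-butyl-5-{[tert-butyl(dimethyl)silyl]methylidene}furan-2(5H)-one | CCCCC1=C(Br)/C(=C/[Si](C)(C)C(C)(C)C)OC1=O | intermediate
8 | 4,5-dibromo-5-{bromo[tert-butyl(dimethyl)silyl]methyl}-3-butylfuran-2(5H)-one, racemic; relative configuration of the two new centres left open because both are destroyed in the same step | CCCCC1=C(Br)C(Br)(C(Br)[Si](C)(C)C(C)(C)C)OC1=O | intermediate (not isolated)
9 | (Z)-4-bromo-5-(bromomethylidene)-3-butylfuran-2(5H)-one | CCCCC1=C(Br)/C(=C/Br)OC1=O | intermediate
10 | 4,5-dibromo-3-butyl-5-(dibromomethyl)furan-2(5H)-one, racemic at C5 | CCCCC1=C(Br)C(Br)(C(Br)Br)OC1=O | intermediate (not isolated)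
11 | 4-bromo-3-butyl-5-(dibromomethylidene)furan-2(5H)-one | CCCCC1=C(Br)C(=C(Br)Br)OC1=O | target

**Step count and risk**

Total steps: 5. Longest linear sequence: 5 steps (from hexanoyl chloride 1).

Steps most likely to fail:

1. Step 2. The alkynyl silyl group may be lost under silver and base, with the freed alkyne trapped as silver acetylide. The carboxylate oxygen may attack C6 in the 6-endo mode, or the enolate may add to a second ynone faster than it is carboxylated. The fallback drops the alkyne/CO2 logic and builds the ring by Dieckmann condensation, which fixes the ring size. It sets out from hexanoyl chloride 1. Acylation of ethyl glycolate (pyridine, CH2Cl2, 0 °C) should give ethyl 2-(hexanoyloxy)acetate F1. Intramolecular Claisen condensation with t-BuOK in THF should close it to 3-butyl-4-hydroxyfuran-2(5H)-one F2. Its dianion (LDA, 2.2 equiv, THF, −78 °C) is formylated at C5 with ethyl formate to give (E)-3-butyl-4-hydroxy-5-(hydroxymethylidene)furan-2(5H)-one F3. Excess oxalyl bromide and DMF in CH2Cl2 then exchange both enolic hydroxyls for bromide, and the route is rejoined at compound 9 before step 5.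

2. Step 4. Bromine addition to the hindered, electron-poor exocyclic alkene may be slow, and fluoride may attack the bromolactone (substitution at C4 or ring opening) instead of triggering loss of silicon. The fallback separates removal of silicon from introduction of bromine. It sets out from compound 7. Protodesilylation with TfOH in CH2Cl2 at 0 °C (ipso protonation at C6 through the same O1- and β-silicon-stabilised cation; the bromofuranone core tolerates strong acid) should give 4-bromo-3-butyl-5-methylidenefuran-2(5H)-one F4. Bromine addition in CH2Cl2 should give 4,5-dibromo-5-(bromomethyl)-3-butylfuran-2(5H)-one F5. Dehydrobromination with i-Pr2NEt at 0 °C rejoins the route at compound 9.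

3. Step 3. The HBr released may protodesilylate the vinylsilane, or activation of the C4 oxygen may stay incomplete. The fallback avoids acid by going through a sulfonate. It sets out from compound 6. Triflation with Tf2O and i-Pr2NEt in CH2Cl2 at −78 °C should give (Z)-3-butyl-5-{[tert-butyl(dimethyl)silyl]methylidene}-2-oxo-2,5-dihydrofuran-4-yl trifluoromethanesulfonate F6. Addition–elimination with LiBr in acetone at 20 °C on this vinylogous acyl triflate rejoins the route at compound 7.

Further compounds
F1 | step 2 | ethyl 2-(hexanoyloxy)acetate | CCCCCC(=O)OCC(=O)OCC
F2 | step 2 | 3-butyl-4-hydroxyfuran-2(5H)-one | CCCCC1=C(O)COC1=O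
F3 | step 2 | (E)-3-butyl-4-hydroxy-5-(hydroxymethylidene)furan-2(5H)-one | CCCCC1=C(O)/C(=C\O)OC1=O
F4 | step 4 | 4-bromo-3-butyl-5-methylidenefuran-2(5H)-one | CCCCC1=C(Br)C(=C)OC1=O
F5 | step 4 | 4,5-dibromo-5-(bromomethyl)-3-butylfuran-2(5H)-one, racemic | CCCCC1=C(Br)C(Br)(CBr)OC1=O
F6 | step 3 | (Z)-3-butyl-5-{[tert-butyl(dimethyl)silyl]methylidene}-2-oxo-2,5-dihydrofuran-4-yl trifluoromethanesulfonate | CCCCC1=C(OS(=O)(=O)C(F)(F)F)/C(=C/[Si](C)(C)C(C)(C)C)OC1=O
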